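**Assumption:** Bryostatin numbering C1–C27 is used throughout. The C13 and C21 enoate E/Z mixtures are assumed separable, and the C9 hemiketal is assumed to form as the anomerically stabilised (9S) isomer.

## Retrosynthetic overview
1. Bryostatin 16 comes from hydration of a C9 exocyclic enol ether. That enol ether comes from Au-catalysed 6-exo-dig hydroalkoxylation (C5-OH onto C9≡C10), which forms ring A before the macrolactone closes. The macrolactone closes last (Yamaguchi, C1 acid onto C25-OH).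
2. The seco-ester comes from a Julia–Kocienski olefination forming C16=C17 between a ring-B aldehyde and a ring-C PT-sulfone.
3. **Key step:** Ti(III) homolysis of the C7–C8 trisubstituted epoxide gives the tertiary C8 radical, which is trapped by the ring-B bromoalkyne. This forms the hindered C8 quaternary centre and the C8–C9 bond, and C7 keeps the epoxide's configuration.
4. Ring B comes from a Jacobsen hetero-Diels–Alder reaction, conjugate addition and epimerisation. Ring C comes from a boron aldol and a 6-endo-dig oxa-Michael cyclisation. Rings form in the order B, C, A, then the macrocycle.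

## Route (33 steps)

**Step 1**
Reactants: 1 (4-methylpent-3-en-1-ol)
Product: 2 ((S)-2-(3,3-dimethyloxiran-2-yl)ethanol)
Conditions: Shi fructose-derived ketone (30 mol%), Oxone, K2CO3, Bu4NHSO4, MeCN/DMM/aq. EDTA pH 10.5, 0 °C
Reagents that add atoms: Oxone (O source), OOS(=O)(=O)[O-].[K+]
Why: Shi asymmetric epoxidation of the trisubstituted alkene, with the ketone enantiomer chosen to give (S), sets C7, which becomes the C7 carbinol.

**Step 2**
Reactants: 2
Product: 3 ((S)-2-(3,3-dimethyloxiran-2-yl)acetaldehyde)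
Conditions: DMP, NaHCO3, CH2Cl2, 0 °C
Reagents that add atoms: none
Why: Buffered Dess–Martin oxidation leaves the epoxide intact; the base-sensitive β,γ-epoxy aldehyde is used immediately.

**Step 3**
Reactants: 3
Product: 4 ((2R)-1-[(2S)-3,3-dimethyloxiran-2-yl]pent-4-en-2-ol)
Conditions: (Ipc)2B-allyl (pinene enantiomer that gives the R carbinol), Et2O, –78 °C; then NaBO3 workup
Reagents that add atoms: B-allyldiisopinocampheylborane, C=CCB(C1CC2CC(C1C)C2(C)C)C1CC2CC(C1C)C2(C)C
Why: Brown allylation is reagent-controlled and sets C5 (R), 1,3-anti to C7.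

**Step 4**
Reactants: 4
Product: 5 (C5-TES ether of 4)
Conditions: TESCl, imidazole, DMF, 25 °C
Reagents that add atoms: TESCl, CC[Si](CC)(CC)Cl
Why: Silyl protection; TES is the most labile silyl group in the route and is removed selectively later.

**Step 5**
Reactants: 5
Product: 6 ((3S)-4-[(2S)-3,3-dimethyloxiran-2-yl]-3-(TESO)butanal)
Conditions: O3, CH2Cl2, –78 °C; then PPh3
Reagents that add atoms: ozone, O=[O+][O-]
Why: Ozonolysis of the terminal alkene, which is the only alkene present; the epoxide is inert to ozone.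

**Step 6**
Reactants: 6
Product: 7 (methyl (3R,5R)-6-[(2S)-3,3-dimethyloxiran-2-yl]-3-hydroxy-5-(TESO)hexanoate)
Conditions: Ti(OiPr)4/tridentate Schiff-base catalyst (Carreira), Et2O, 0 °C; pH 7 buffer workup
Reagents that add atoms: 1-methoxy-1-TBSO-ethene, COC(=C)O[Si](C)(C)C(C)(C)C
Why: The Carreira Mukaiyama acetate aldol is catalyst-controlled, sets C3 (R) 1,3-anti to C5, and installs C1/C2.

**Step 7**
Reactants: 7
Product: 8 (methyl (3R,5S)-3-(TBSO)-6-[(2S)-3,3-dimethyloxiran-2-yl]-5-(TESO)hexanoate; the 5R→5S label change is only a CIP priority change)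
Conditions: TBSOTf, 2,6-lutidine, CH2Cl2, –78 °C
Reagents that add atoms: TBSOTf, CC(C)(C)[Si](C)(C)OS(=O)(=O)C(F)(F)F
Why: Protects the C3 alcohol as the robust silyl ether that survives to the end; the lutidine buffer protects the epoxide.

**Step 8**
Reactants: 9 ((E)-4-methoxybut-3-en-2-one)
Product: 10 (Danishefsky diene, 1-methoxy-3-(trimethylsiloxy)buta-1,3-diene)
Conditions: TMSCl, Et3N, ZnCl2 (cat.), benzene, 40 °C
Reagents that add atoms: TMSCl, C[Si](C)(C)Cl
Why: Standard silyl enol ether formation from the enone.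

**Step 9**
Reactants: 11 (3-(trimethylsilyl)propynal) and 10
Product: 12 ((2S)-2-[(trimethylsilyl)ethynyl]-2,3-dihydro-4H-pyran-4-one)
Conditions: chiral Cr(III)–Schiff-base catalyst (Jacobsen; enantiomer chosen for 2S), acetone, 4 Å MS, –20 °C; then TFA, CH2Cl2
Reagents that add atoms: none
Why: The Jacobsen hetero-Diels–Alder reaction sets C11 (S) and delivers the ring-B skeleton with C13 already at the ketone oxidation level.

**Step 10**
Reactants: 12
Product: 13 ((2S,6R)-2-[(trimethylsilyl)ethynyl]-6-vinyltetrahydropyran-4-one, 2,6-cis)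
Conditions: CH2=CHMgBr, CuBr·SMe2, THF, –78 °C; then DBU, CH2Cl2, 25 °C
Reagents that add atoms: vinylmagnesium bromide, C=C[Mg]Br
Why: Cuprate 1,4-addition gives mainly the 2,6-trans ketone, and DBU epimerises it through retro-/re-oxa-Michael to the thermodynamic 2,6-cis isomer, which sets C15 (R).

**Step 11**
Reactants: 13
Product: 14 (methyl (2E)-2-[(2S,6R)-6-ethenyl-2-(TMS-ethynyl)oxan-4-ylidene]acetate; CO2Me anti to C12)
Conditions: (MeO)2P(O)CH2CO2Me, LiCl, DBU, MeCN, 0 °C; separate E/Z by chromatography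
Reagents that add atoms: methyl dimethylphosphonoacetate, COP(=O)(OC)CC(=O)OC
Why: Masamune–Roush HWE builds the exocyclic C13 enoate under mild conditions that avoid ring opening.

**Step 12**
Reactants: 14
Product: 15 (methyl (2E)-2-[(2S,6R)-2-(bromoethynyl)-6-ethenyloxan-4-ylidene]acetate)
Conditions: NBS, AgF, MeCN, 25 °C, dark
Reagents that add atoms: NBS, BrN1C(=O)CCC1=O
Why: Ag-mediated conversion of the TMS-alkyne into the bromoalkyne, which serves as the radical trap.

**Step 13 (key radical step)**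
Reactants: 8 and 15
Product: 16 (C1–C16 fragment with the new C8–C9 bond and free C7–OH)
Conditions: Cp2TiCl2 (20 mol%), Zn, 2,4,6-collidine·HCl, THF, 25 °C
Reagents that add atoms: none
Why: **Proposed new method:** Cp2TiCl reductively opens the trisubstituted epoxide to the tertiary C8 radical with C7–OTi. The radical adds ipso to the bromoalkyne, and the vinyl radical expels Br• to give the internal alkyne, so C7 keeps its configuration and C8 (gem-dimethyl) needs no new stereocentre. The closest known reactions are Gansäuer/Nugent–RajanBabu Ti(III) epoxide-opening radical additions and radical alkynylation of tertiary radicals with alkynyl halides.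

**Step 14**
Reactants: 16
Product: 17 (C7 pivalate of 16)
Conditions: PivCl, pyridine, DMAP, 60 °C
Reagents that add atoms: PivCl, CC(C)(C)C(=O)Cl
Why: Acylation installs the target C7 pivalate; forcing conditions are needed for the neopentylic alcohol.

**Step 15**
Reactants: 17
Product: 18 (ring-B C16 aldehyde)
Conditions: OsO4 (5 mol%), NaIO4, 2,6-lutidine, dioxane/H2O, 25 °C
Reagents that add atoms: NaIO4 (O source), [Na+].[O-]I(=O)(=O)=O
Why: Lemieux–Johnson cleavage is selective for the monosubstituted vinyl group over the hindered internal alkyne and the electron-poor exocyclic enoate.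

**Step 16**
Reactants: 19 (hydroxypivaldehyde)
Product: 20 (2,2-dimethylbut-3-yn-1-ol)
Conditions: Bestmann–Ohira reagent, K2CO3, MeOH, 25 °C
Reagents that add atoms: dimethyl (1-diazo-2-oxopropyl)phosphonate, COP(=O)(OC)C(=[N+]=[N-])C(C)=O
Why: The non-enolisable aldehyde converts cleanly to the terminal alkyne, making the C18 quaternary centre with no extra steps.

**Step 17**
Reactants: 20
Product: 21 (PT sulfide, HC≡C–CMe2–CH2–S-PT)
Conditions: 1-phenyl-1H-tetrazole-5-thiol, PPh3, DIAD, THF, 0 → 40 °C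
Reagents that add atoms: 1-phenyl-1H-tetrazole-5-thiol, Sc1nnnn1-c1ccccc1
Why: Mitsunobu thioetherification prepares the Julia partner (SN2 at a neopentyl carbon, so heating is needed).

**Step 18**
Reactants: 21
Product: 22 (5,5-dimethyl-6-(PT-thio)hex-3-yn-2-one)
Conditions: n-BuLi (1.05 equiv), THF, –78 °C; then MeC(O)N(OMe)Me
Reagents that add atoms: N-methoxy-N-methylacetamide, CC(=O)N(C)OC
Why: The lithium acetylide is acylated by the Weinreb amide to give the methyl ynone (C19–C22).

**Step 19**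
Reactants: 23 (methyl (R)-lactate)
Product: 24 (methyl (R)-2-(TBSO)propanoate)
Conditions: TBSCl, imidazole, DMF, 25 °C
Reagents that add atoms: TBSCl, CC(C)(C)[Si](C)(C)Cl
Why: Protects the C26 oxygen; the lactate stereocentre becomes C26 (R).

**Step 20**
Reactants: 24
Product: 25 ((R)-2-(TBSO)propanal)
Conditions: DIBAL-H, CH2Cl2, –78 °C
Reagents that add atoms: none
Why: Partial ester reduction at low temperature stops at the aldehyde.

**Step 21**
Reactants: 25
Product: 26 ((2R,3R)-2-(TBSO)hex-5-en-3-ol, the C25 homoallylic alcohol)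
Conditions: (Ipc)2B-allyl (pinene enantiomer giving the 25R alcohol), Et2O, –78 °C; then NaBO3 workup
Reagents that add atoms: B-allyldiisopinocampheylborane, C=CCB(C1CC2CC(C1C)C2(C)C)C1CC2CC(C1C)C2(C)C
Why: Reagent-controlled Brown allylation sets C25 (R), syn to C26, and overrides the substrate's own facial bias.

**Step 22**
Reactants: 26
Product: 27 (C25-TES ether)
Conditions: TESOTf, 2,6-lutidine, CH2Cl2, –78 °C
Reagents that add atoms: TESOTf, CC[Si](CC)(CC)OS(=O)(=O)C(F)(F)F
Why: Protection; this TES is removed together with the C5 TES in Step 29.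

**Step 23**
Reactants: 27
Product: 28 (C23 aldehyde)
Conditions: O3, CH2Cl2, –78 °C; then PPh3
Reagents that add atoms: ozone, O=[O+][O-]
Why: Ozonolysis of the terminal alkene gives the β-silyloxy aldehyde for the aldol.

**Step 24**
Reactants: 22 and 28
Product: 29 (β-hydroxy ynone; C23 carbinol R by CIP in this intermediate, C23/C25 1,3-anti)
Conditions: Cy2BCl, Me2NEt, Et2O, 0 °C; then 28, –78 °C; pH 7 buffer/MeOH/H2O2 workup at 0 °C
Reagents that add atoms: none
Why: The boron aldol of a methyl ketone with a β-silyloxy aldehyde is 1,3-anti selective (Evans/Paterson model), matching the C23/C25 anti relationship.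

**Step 25**
Reactants: 29
Product: 30 (2,3-dihydropyran-4-one, ring C)
Conditions: PMe3 (20 mol%), CH2Cl2, 25 °C
Reagents that add atoms: none
Why: Phosphine-catalysed 6-endo-dig oxa-Michael addition of the C23-OH to the ynone closes ring C with the C19=C20 enol ether, and C23 is untouched.

**Step 26**
Reactants: 30
Product: 31 (ring-C dienoate; CO2Me cis to C22)
Conditions: (MeO)2P(O)CH2CO2Me, KHMDS, 18-crown-6, THF, –20 → 40 °C; separate isomers
Reagents that add atoms: methyl dimethylphosphonoacetate, COP(=O)(OC)CC(=O)OC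
Why: HWE olefination of the vinylogous-ester carbonyl builds the exocyclic C21 enoate, done while the sulfur is still a sulfide.

**Step 27**
Reactants: 31
Product: 32 (PT-sulfone)
Conditions: (NH4)6Mo7O24·4H2O (10 mol%), H2O2, EtOH, 0 °C
Reagents that add atoms: hydrogen peroxide, OO
Why: Molybdate-catalysed sulfide oxidation is selective over the push–pull dienoate.

**Step 28**
Reactants: 18 and 32
Product: 33 (seco-methyl ester with E C16=C17 alkene)
Conditions: KHMDS, DME/THF, –78 → 25 °C
Reagents that add atoms: none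
Why: Julia–Kocienski olefination of the neopentylic PT-sulfone with the α-alkoxy aldehyde forms the trans C16=C17 alkene.

**Step 29**
Reactants: 33
Product: 34 (C5,C25-diol; TBS at C3 and C26 retained)
Conditions: PPTS, MeOH, 0 → 25 °C
Reagents that add atoms: none
Why: TES ethers are cleaved selectively in the presence of TBS ethers, the pivalate and the esters.

**Step 30**
Reactants: 34
Product: 35 (ring A as the C9 exocyclic enol ether)
Conditions: Ph3PAuCl/AgOTf (5 mol%), 2,6-di-tert-butylpyridine, CH2Cl2, 4 Å MS, 25 °C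
Reagents that add atoms: none
Why: Au(I)-catalysed 6-exo-dig hydroalkoxylation of C5-OH onto C9 forms ring A; attack at C9 is favoured because the propargylic C11 oxygen disfavours attack at C10, and the C8 gem-dimethyl group helps cyclisation.

**Step 31**
Reactants: 35
Product: 36 (seco-hydroxy acid)
Conditions: LiOH·H2O, THF/H2O, 0 °C
Reagents that add atoms: lithium hydroxide, [Li+].[OH-]
Why: The unhindered C1 methyl ester is cleaved in preference to the hindered conjugated enoates and the pivalate; 0 °C avoids β-elimination of the C3 silyl ether.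

**Step 32**
Reactants: 36
Product: 37 (macrolactone, C1–O25)
Conditions: 2,4,6-Cl3C6H2COCl, Et3N, THF; then DMAP, toluene, 80 °C, 2 mM
Reagents that add atoms: none
Why: Yamaguchi macrolactonisation proceeds with a single free alcohol, because C5 is already consumed in ring A.

**Step 33**
Reactants: 37
Product: 38 (bryostatin 16)
Conditions: 48% aq. HF, MeCN, 0 → 25 °C
Reagents that add atoms: water, O
Why: Aqueous HF removes the C3 and C26 TBS ethers, and protonation of the C9 enol ether at C10 followed by water capture gives the C9 hemiketal under anomeric control (9S).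

## Compound list
1 | 4-methylpent-3-en-1-ol | CC(C)=CCCO | starting material
2 | (S)-2-(3,3-dimethyloxiran-2-yl)ethanol | OCC[C@@H]1OC1(C)C | intermediate
3 | (S)-2-(3,3-dimethyloxiran-2-yl)acetaldehyde | O=CC[C@@H]1OC1(C)C | intermediate
4 | (2R)-1-[(2S)-3,3-dimethyloxiran-2-yl]pent-4-en-2-ol | C=CC[C@@H](O)C[C@@H]1OC1(C)C | intermediate
5 | TES ether of 4 | C=CC[C@@H](O[Si](CC)(CC)CC)C[C@@H]1OC1(C)C | intermediate
6 | C3 aldehyde | O=CC[C@@H](O[Si](CC)(CC)CC)C[C@@H]1OC1(C)C | intermediate
7 | β-hydroxy ester | COC(=O)C[C@H](O)C[C@@H](O[Si](CC)(CC)CC)C[C@@H]1OC1(C)C | intermediate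
8 | epoxide radical precursor | COC(=O)C[C@H](O[Si](C)(C)C(C)(C)C)C[C@@H](O[Si](CC)(CC)CC)C[C@@H]1OC1(C)C | intermediate
9 | (E)-4-methoxybut-3-en-2-one | COC=CC(C)=O | starting material
10 | Danishefsky diene | COC=CC(=C)O[Si](C)(C)C | intermediate
11 | 3-(trimethylsilyl)propynal | C[Si](C)(C)C#CC=O | starting material
12 | (2S)-2-(TMS-ethynyl)-2,3-dihydro-4H-pyran-4-one | O=C1C[C@@H](C#C[Si](C)(C)C)OC=C1 | intermediate
13 | 2,6-cis-THP-4-one | O=C1C[C@@H](C#C[Si](C)(C)C)O[C@@H](C=C)C1 | intermediate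
14 | C13 enoate | COC(=O)/C=C1/C[C@@H](C#C[Si](C)(C)C)O[C@@H](C=C)C1 | intermediate
15 | bromoalkyne | COC(=O)/C=C1/C[C@@H](C#CBr)O[C@@H](C=C)C1 | intermediate
16 | radical product | COC(=O)C[C@H](O[Si](C)(C)C(C)(C)C)C[C@@H](O[Si](CC)(CC)CC)C[C@H](O)C(C)(C)C#C[C@@H]1C/C(=C/C(=O)OC)C[C@H](C=C)O1 | intermediate
17 | C7 pivalate | COC(=O)C[C@H](O[Si](C)(C)C(C)(C)C)C[C@@H](O[Si](CC)(CC)CC)C[C@H](OC(=O)C(C)(C)C)C(C)(C)C#C[C@@H]1C/C(=C/C(=O)OC)C[C@H](C=C)O1 | intermediate
18 | ring-B aldehyde | COC(=O)C[C@H](O[Si](C)(C)C(C)(C)C)C[C@@H](O[Si](CC)(CC)CC)C[C@H](OC(=O)C(C)(C)C)C(C)(C)C#C[C@@H]1C/C(=C/C(=O)OC)C[C@H](C=O)O1 | intermediate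
19 | hydroxypivaldehyde | CC(C)(CO)C=O | starting material
20 | 2,2-dimethylbut-3-yn-1-ol | C#CC(C)(C)CO | intermediate
21 | PT sulfide | C#CC(C)(C)CSc1nnnn1-c1ccccc1 | intermediate
22 | methyl ynone | CC(=O)C#CC(C)(C)CSc1nnnn1-c1ccccc1 | intermediate
23 | methyl (R)-lactate | C[C@@H](O)C(=O)OC | starting material
24 | methyl (R)-2-(TBSO)propanoate | C[C@@H](O[Si](C)(C)C(C)(C)C)C(=O)OC | intermediate
25 | (R)-2-(TBSO)propanal | C[C@@H](O[Si](C)(C)C(C)(C)C)C=O | intermediate
26 | (2R,3R)-2-(TBSO)hex-5-en-3-ol (C25 alcohol) | C[C@@H](O[Si](C)(C)C(C)(C)C)[C@H](O)CC=C | intermediate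
27 | C25-TES ether | C[C@@H](O[Si](C)(C)C(C)(C)C)[C@H](O[Si](CC)(CC)CC)CC=C | intermediate
28 | C23 aldehyde | C[C@@H](O[Si](C)(C)C(C)(C)C)[C@H](O[Si](CC)(CC)CC)CC=O | intermediate
29 | β-hydroxy ynone | C[C@@H](O[Si](C)(C)C(C)(C)C)[C@H](O[Si](CC)(CC)CC)C[C@@H](O)CC(=O)C#CC(C)(C)CSc1nnnn1-c1ccccc1 | intermediate
30 | ring-C dihydropyranone | C[C@@H](O[Si](C)(C)C(C)(C)C)[C@H](O[Si](CC)(CC)CC)C[C@@H]1CC(=O)C=C(O1)C(C)(C)CSc1nnnn1-c1ccccc1 | intermediate
31 | ring-C dienoate sulfide | C[C@@H](O[Si](C)(C)C(C)(C)C)[C@H](O[Si](CC)(CC)CC)C[C@@H]1C/C(=C\C(=O)OC)C=C(O1)C(C)(C)CSc1nnnn1-c1ccccc1 | intermediate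
32 | ring-C PT-sulfone | C[C@@H](O[Si](C)(C)C(C)(C)C)[C@H](O[Si](CC)(CC)CC)C[C@@H]1C/C(=C\C(=O)OC)C=C(O1)C(C)(C)CS(=O)(=O)c1nnnn1-c1ccccc1 | intermediate
33 | Julia product | COC(=O)C[C@H](O[Si](C)(C)C(C)(C)C)C[C@@H](O[Si](CC)(CC)CC)C[C@H](OC(=O)C(C)(C)C)C(C)(C)C#C[C@@H]1C/C(=C/C(=O)OC)C[C@H](/C=C/C(C)(C)C2=C/C(=C/C(=O)OC)C[C@@H](C[C@@H](O[Si](CC)(CC)CC)[C@@H](C)O[Si](C)(C)C(C)(C)C)O2)O1 | intermediate
34 | C5,C25-diol | COC(=O)C[C@H](O[Si](C)(C)C(C)(C)C)C[C@@H](O)C[C@H](OC(=O)C(C)(C)C)C(C)(C)C#C[C@@H]1C/C(=C/C(=O)OC)C[C@H](/C=C/C(C)(C)C2=C/C(=C/C(=O)OC)C[C@@H](C[C@@H](O)[C@@H](C)O[Si](C)(C)C(C)(C)C)O2)O1 | intermediate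
35 | ring-A enol ether | COC(=O)C[C@H](O[Si](C)(C)C(C)(C)C)C[C@@H]1C[C@H](OC(=O)C(C)(C)C)C(C)(C)C(O1)=C[C@@H]2C/C(=C/C(=O)OC)C[C@H](/C=C/C(C)(C)C3=C/C(=C/C(=O)OC)C[C@@H](C[C@@H](O)[C@@H](C)O[Si](C)(C)C(C)(C)C)O3)O2 | intermediate
36 | seco-hydroxy acid | OC(=O)C[C@H](O[Si](C)(C)C(C)(C)C)C[C@@H]1C[C@H](OC(=O)C(C)(C)C)C(C)(C)C(O1)=C[C@@H]2C/C(=C/C(=O)OC)C[C@H](/C=C/C(C)(C)C3=C/C(=C/C(=O)OC)C[C@@H](C[C@@H](O)[C@@H](C)O[Si](C)(C)C(C)(C)C)O3)O2 | intermediate
37 | macrolactone enol ether | O=C1C[C@H](O[Si](C)(C)C(C)(C)C)C[C@@H]2C[C@H](OC(=O)C(C)(C)C)C(C)(C)C(O2)=C[C@@H]3C/C(=C/C(=O)OC)C[C@H](/C=C/C(C)(C)C4=C/C(=C/C(=O)OC)C[C@@H](C[C@@H](O1)[C@@H](C)O[Si](C)(C)C(C)(C)C)O4)O3 | intermediate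
38 | bryostatin 16 | COC(=O)/C=C1/C[C@H]2C[C@]3(O)O[C@H](C[C@@H](O)CC(=O)O[C@@H]([C@@H](C)O)C[C@@H]4C/C(=C\C(=O)OC)C=C(O4)C(C)(C)/C=C/[C@@H](C1)O2)C[C@H](OC(=O)C(C)(C)C)C3(C)C | target

## Totals
Total steps: 33. Longest linear sequence: 16 (Steps 1–7, 13–15, 28–33).

**Three steps most likely to fail**
1. **Step 13 (Ti(III) radical alkynylation).** The tertiary radical may be reduced by a second Ti(III) to give allylic-alcohol side products, or add sluggishly to the alkyl-substituted bromoalkyne. Fallback: change the radical source and coupling mode by making the tertiary NHPI ester from an isobutyrate-aldol acid and running a Ni/Fe-catalysed decarboxylative alkynylation with the ring-B alkynylzinc derived from the terminal alkyne.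
2. **Step 26 (HWE on the vinylogous ester).** It may be sluggish or give the wrong C21 geometry. Fallback: install the C21 enoate before ring closure by HWE on the ynone, then close ring C by Pd-catalysed 6-endo-dig cycloisomerisation of the enynoate alcohol.
3. **Step 28 (Julia–Kocienski olefination).** The hindered neopentylic sulfone and the base-labile ring B and ring C could give epimerisation, ring opening or a poor E/Z ratio. Fallback: replace the C16 aldehyde and C17 sulfone with vinyl partners and form C16=C17 by Ru-catalysed cross-metathesis.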